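Start with an easy sum: add the two products in each run. Wednesday's run holds 68.5% on average over its last two readings, and Thursday's run, the flask asked about, holds 54.0% at its last reading, 5.00 min.

| flask | left-handed substrate | right-handed substrate | solid reagent | free catalyst | racemization catalyst | remark | time |
|---|---|---|---|---|---|---|---|
| Thursday's | 0.16 M | 0.16 M | 2.5 equiv | 0.51 mol% | 2.5 mol% | the very flask that is asked about, followed so far |  |
| Wednesday's | 0.24 M | 0.24 M | 2.5 equiv | 0.51 mol% | 2.5 mol% | run made earlier |  |
| flask | 0.16 M | 0.16 M | 2.50 equiv | 0.51 mol% | 2.5 mol% |  | 12 min |

| run | time / min | left-handed product / % | right-handed product / % |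
|---|---|---|---|
| Thursday's | 0.833 | 17 | 7 |
| Thursday's | 1.50 | 30 | 15 |
| Thursday's | 2.50 | 34 | 15 |
| Thursday's | 3.00 | 39 | 16 |
| Thursday's | 4.00 | 36 | 16 |
| Thursday's | 5.00 | 41 | 13 |
| Wednesday's | 1.00 | 21 | 11 |
| Wednesday's | 1.50 | 30 | 16 |
| Wednesday's | 2.50 | 43 | 16 |
| Wednesday's | 4.00 | 47 | 21 |
| Wednesday's | 8.00 | 50 | 17 |
| Wednesday's | 12.0 | 51 | 19 |

(scatter of a reading: 2 percentage points)

- free catalyst is single-handed; left-handed substrate and right-handed substrate are mirror images of each other, charged as a racemate, each of them at the stated concentration
- given per volume of solution although it is solid: solid reagent
- the analysis behind the earlier runs scatters by 2 percentage points, standard deviation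
- at the start none of the solid reagent is in solution
- an excess is the difference of the two amounts in percent of their sum
- an excess is below zero if the other one leads

- left-handed product and right-handed product together, in percent of the left-handed substrate and right-handed substrate charged together, at 12 min
- excess of left-handed product over right-handed product in the product at 12 min
- whether the exchange between left-handed substrate and right-handed substrate keeps pace with the reaction: how far the product's excess at 12 min gets from its value without exchange to its value with instant exchange (above 80% keeps pace, below 20% hardly takes part, else lags behind)

Two chemists argue over what Thursday's flask holds at 12 min. The second expects the stop to come with the solid reagent. Both flasks got 2.5 equiv, so she expects one common ceiling, and she expects Thursday's flask, the more dilute, to climb on to Wednesday's 68.5%.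

The first expects the free catalyst to die. She supposes that substrate falls in proportion to what is left, while catalyst is lost at a pace that ignores the substrate. Each bit of catalyst lost then takes a fixed slice off the logarithm of the fraction left, and the total slice follows the catalyst per volume. On Wednesday's last two readings that logarithm, sign reversed, is 1.16. Scaled to Thursday's charge of catalyst it is 0.770. This is the reach, minus the natural logarithm of the fraction of substrate left once the catalyst is spent.

The reach gives her a first answer of 53.7% of product. That answer goes back in once: with one solid reagent taken for each product, it asks for 53.7% of an equivalent on the two substrates together, and 1.25 equivalents stand charged on them together, so by her count the reagent does not stop the flask. Thursday's 54.0%, not used in the reckoning, lands beside it.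

The forecast takes the first chemist's side, a little above her reckoning: 55%, an excess of 42%, and exchange that keeps pace. Its ground: “Excess solid reagent rules out reagent shortage, so the catalyst is probably dying”.

The flask gives 52.6%, an excess of 46.3%, and exchange that keeps pace, 94% of the way to the excess with instant exchange.

    partner + free catalyst + left-handed substrate → free catalyst + left-handed product (k = 550 M⁻² s⁻¹)
    partner + free catalyst + right-handed substrate → free catalyst + right-handed product (k = 198 M⁻² s⁻¹)
    left-handed substrate + racemization catalyst ⇌ right-handed substrate + racemization catalyst, rate k3*[racemization catalyst]*[left-handed substrate] forward; the back reaction follows from the equilibrium constant (k = 27.5 M⁻¹ s⁻¹)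
    solid reagent ⇌ partner, rate k4*(cs4 - [partner]) while solid is left; crystals form when [partner] > cs4 (solubility = 0.0600 M, k = 0.0636 s⁻¹)
    partner + free catalyst → spent catalyst (k = 0.407 M⁻¹ s⁻¹)
    2 partner → self-condensation product (k = 0.0890 M⁻¹ s⁻¹)

That yield is a reach of 0.747, beside the 0.770 carried from Wednesday, and in the flask at 6.00 min free catalyst stands at 0.147% of its charge with solid reagent still at 11.3% of its own. The second chemist's view has its region in the neighbour flask charged with 1.00 equiv of solid reagent. There solid reagent, the limiting reagent, is first to run out, at 0%, with free catalyst still at 20.3% at 12.0 min, and the yield falls below the forecast's 55%. The reach taken for the 79.7% of catalyst spent there is 0.614, which reckons 45.9%, and that neighbour flask gives 44.8%.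

The readings stem from a simulated flask on assumed constants; noise was put on by code.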